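## Analysis of the target

The target (41), the gibberellin numbered 17 in the A series, is a tetracyclic C20 triacid in which a cyclohexane (ring A) is trans-fused to a cyclopentane (ring B) whose atom C8 is also a bridgehead of the bicyclo[3.2.1]octane formed by rings C and D. It has seven stereocentres (C4, C5, C6, C8, C9, C10 and C13), of which C4, C8 and C10 are quaternary carbons and C13 is a bridgehead tertiary alcohol. With gibberellane numbering and β defined as the face of ring B that carries H5, the groups H9, the C7 carboxyl and C15 are β, whereas the C19 and C20 carboxyls, C11 and C14 are α; C19 and C20 are 1,3-diaxial on ring A and the C18 methyl group is equatorial. The sensitive groups are the 13-hydroxy-16-methylene unit, which undergoes Wagner–Meerwein rearrangement in protic acid, its 16-oxo precursor, an α-ketol that rearranges as the alkoxide, and C6, which can epimerise next to the C7 carboxyl. The two tertiary esters at C4 and C10 resist hydrolysis, which narrows the choice of the last deprotection. The difficulty lies in the contiguous block C4–C5–C10–C9–C8–C6, with three quaternary carbons, a trans A/B fusion with an angular carboxyl, and a C8 that is both spiro and bridgehead. The strategy rests on the fact that C8 is the only atom shared by ring B (C5, C6, C8, C9, C10) and ring D (C8, C14, C13, C16, C15), so that these two rings form a spiro[4.4]nonane and ring C is only the two-carbon bridge C11–C12 from C9 to C13. A spirocycle with a vinyl group on C9 and a vinyl carbinol at C13 is therefore one olefin metathesis away from the tetracycle.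

## Retrosynthetic reasoning

**41 ⇐ 40 ⇐ 38.** The three carboxyls are carried as methyl esters and freed last, by thiolate attack at the methyl groups of 40. The tertiary esters at C4 and C10 do not hydrolyse, and acid would rearrange the 13-hydroxy-16-ene. The C16=C17 bond is cut next (carbonyl olefination of 38). This keeps the exocyclic alkene out of all earlier steps and lets C16 be a plain oxygenated carbon until then. The C13 hydroxyl is silylated for that step because a free α-ketol alkoxide would rearrange.

**37 ⇐ 36 ⇐ 35 ⇐ 34.** The C16 ketone comes from the secondary alcohol 36, which is the ring-opened form of a lactone between C7 and the C16 oxygen (35, 34). An acetal at C16 would be a passive spectator. The lactone instead protects the C7 carboxyl and the C16 oxygen with one group, locks C6 in its natural configuration, and (see below) is the device that distinguishes C16 from C13.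

**34 ⇐ 33 (key disconnection).** The C11=C12 bond is cut, which opens ring C to two vinyl groups. C11 and C12 are unsubstituted methylene carbons in 41, so no stereocentre lies on the bond that is formed. The tetracycle is reduced to the spiro[4.4]nonane of rings B and D fused to ring A. The forward step has to join the vinyl group on C9 (α) with the vinyl group of the C13 carbinol, which must sit on the face of ring D turned towards C9.

**33 ⇐ 31 ⇐ 29 + 27.** The C9–C11 bond and the C9–H bond both come from the C9 ketone of 29. This ketone lies between two quaternary carbons; it cannot be enolised and is unlikely to react with bulky phosphorus ylides. A small vinyl nucleophile (27) is added from the open β face, anti to the axial C10 ester. The C9–O bond of carbonate 31 is then replaced by C9–H with inversion, in a palladium-catalysed reduction by formate. Both events use the β face, so H9 ends β and the vinyl group α.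

**29 ⇐ 28 ⇐ 26 + 27 ⇐ 25 ⇐ 23.** The C12–C13 bond is cut to the ketone 26. The vinyl group has to enter from the C9 face, so this addition is placed while C9 is still a flat carbonyl; a substituent on C9 would screen that face. The lactone C16–O bond is cut next. 25 arises from acid 23 by epoxidation of the symmetrical cyclopentene of ring D and opening of the epoxide 24 by the C7 carboxyl. The β-carboxyl reaches only the olefinic carbon on the β side, which becomes C16. This step turns the non-stereogenic spiro atom into the C8 stereocentre and puts the C16 oxygen on the face away from C9. An external reagent could not tell the two olefinic carbons apart.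

**23 ⇐ 22 ⇐ 20 ⇐ 18 + 19.** The C7 carboxyl is kept as a silylated primary alcohol up to 22, so that C6 is not enolisable while strong bases are in use. Ring A is cut at C4–CH3 and C3–C4 (two enolate alkylations at C4). The ring is closed first, so that the methyl group then enters equatorially and leaves the C19 ester axial, cis to C20. Ring A is also cut at C10–C1 (alkylation of β-keto ester 18 with dibromide 19 trans to the C5 substituent, which fixes the trans ring fusion).

**18 ⇐ 15 + 16; 15 ⇐ 13 ⇐ 11.** The C4–C5 bond is cut (conjugate addition of ketene silyl acetal 16 to the alkylidene β-keto ester 15, trans to the C6 substituent). Enone 15 comes from β-keto ester 13. The C9–C10 bond of 13 is cut to spiro lactone 11, whose only enolisable carbon (C10) acylates itself on the lactone carbonyl (C9). This ring closure has no regiochemical alternative.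

**11 ⇐ 9 ⇐ 7 + 8; 7 ⇐ 4 + 5; 4 ⇐ 3 ⇐ 1 + 2.** The C5–C6 bond is cut (Michael addition of the titanium enolate of imide 7 to acrylate 8 under control of auxiliary 5). C6 is the only centre set by an external chiral source; all later centres are relayed from it. The C6–C8 bond is cut last (alkylation of the enolate of 1 with 2). C8 is thus quaternary from the first step and ring D arrives as a symmetrical cyclopentene, so the spiro centre never has to be built on a crowded bicyclic ketone.

## Alternatives that were turned down

Alternative 1: The C9–C10 bond of ring B is disconnected. Ring A becomes an aromatic salicylate and ring C a 4,4-disubstituted cyclohexenone, linked through C6. In the forward step a base forms the phenolate, whose para carbon (the future C10) adds to C9 of the enone. This dearomatises ring A and closes ring B to give the dienone A1.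
- For: it is convergent, ring A costs almost nothing, and the quaternary C10 and ring B come from one bond formation. On convergence it is stronger than the chosen route, which is linear.
- Against, for this target: A1 carries ring A as a cross-conjugated dienone. The C3 carbonyl and the C1=C2 and C4=C5 double bonds all have to be removed, with H5 delivered trans to the angular group and C4 methylated afterwards. The target 41 has no oxygen in ring A, so all of this is correction.
- The ring C carbonyl of A1 is at C12. Closing ring D through C13 therefore leaves a bridgehead C–H that would still have to be hydroxylated, and the C12 oxygen removed. The angular benzyloxymethyl group must be oxidised to the acid.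
- Comparison: the chosen route makes ring A at its final oxidation level and installs the C13 oxygen before ring C exists. It pays with length.

Alternative 2: C8–C9 and C12–C13 are disconnected together. Ring D becomes a silyloxy cyclopentadiene and the carbon chain on C10 an allene. In the forward step a carbophilic platinum or gold catalyst turns the allene into an allyl cation equivalent. This adds across the diene termini in a (4+3) sense, closes rings B and C, and after a 1,2-hydride shift gives A2 with the C11=C12 alkene.
- For: this is the most step-economic option. Two rings, two bonds, the quaternary C8 and the oxygenated bridgehead C13 come from one step, and the allylsilane in A2 is a direct precursor of the C16 methylene. In bonds formed per step it is clearly stronger than a metathesis that forms one bond and no stereocentre.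
- Against: substituted cyclopentadienes scramble by 1,5-hydrogen shifts, so the positions of the silyloxy group, the silylmethyl group and the tether are not secure. The allene has to be built on a neopentyl carbon.
- The one step has to choose the diene face (C8 and C13 relative to C6 and C10), the (4+3) over (4+2) and (3+2) modes, and the direction of the hydride shift (C9). There is no handle to correct any of these afterwards.
- Comparison: the chosen route spreads these decisions over separate substrate-controlled steps of established type and leaves to its key step a ring closure that creates no stereocentre.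

Alternative 3: This is a relay. Rings A, C and D, with their stereocentres, the C13 hydroxyl and the C16 methylene, are taken from the natural ent-kaurane steviol A4. Only ring B is changed. In the forward step an α-diazoketone in the six-membered ring B of an A4 derivative is photolysed in an alcohol. Wolff rearrangement moves C5 to the carbene carbon and the ketene is trapped as the C7 ester, which gives the 13-hydroxy-20-methyl gibberellin dimethyl ester A3 (the dimethyl ester of the gibberellin numbered 53 in the A series).
- For: every stereocentre is secured by the starting material, the ring contraction proceeds with retention at the migrating carbon, and the gibberellane skeleton is reached in far fewer steps. On stereochemical security and step count it is stronger than the chosen route.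
- Against: A3 has a methyl group at C20, whereas 41 needs a carboxyl. That angular methyl lies between C1, C5 and C9, with only the axial C19 carboxyl nearby. It would have to be raised three oxidation levels by directed C–H functionalisation, in the presence of the acid-labile 13-hydroxy-16-ene.
- The route starts from a diterpenoid and is a partial synthesis, not a total synthesis from simple materials.
- Comparison: the chosen route brings C20 in as a carboxyl carbon from acrylate 8 and needs no late C–H oxidation.

Key step: step 18

Remark on the chemistry: gibberellane numbering is used for every intermediate and gibberellane-based names refer to the natural series drawn in the SMILES; α and β refer to ring B (H5 is β); the face of ring D that looks at C9 is called the C9 face and the one that looks at C6 the C6 face; compounds 1, 5 and 16 are taken as purchasable.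

## Route

Step 1
Reactants: 1 methyl cyclopent-3-ene-1-carboxylate; 2 tert-butyl bromoacetate
Product: 3 methyl 1-(2-tert-butoxy-2-oxoethyl)cyclopent-3-ene-1-carboxylate
Conditions: LiN(iPr)2, THF, −78 °C; then 2, −78 → 0 °C
Reagents that add atoms: none
Why: Ester enolate alkylation with a reactive α-bromo ester; it makes C8 quaternary at the start and attaches C6 and C7, with the two carboxyl groups differentiated as methyl and tert-butyl esters.

Step 2
Reactants: 3 methyl 1-(2-tert-butoxy-2-oxoethyl)cyclopent-3-ene-1-carboxylate
Product: 4 2-[1-(methoxycarbonyl)cyclopent-3-en-1-yl]acetic acid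
Conditions: CF3CO2H, CH2Cl2, 0 °C → rt
Reagents that add atoms: none
Why: Acidolysis of the tert-butyl ester (loss of the tert-butyl cation as alkene); the hindered methyl ester and the cis-disubstituted alkene should be inert.

Step 3
Reactants: 4 2-[1-(methoxycarbonyl)cyclopent-3-en-1-yl]acetic acid; 5 (S)-4-benzyl-1,3-oxazolidin-2-one
Product: 7 (S)-4-benzyl-3-{2-[1-(methoxycarbonyl)cyclopent-3-en-1-yl]acetyl}-1,3-oxazolidin-2-one, via mixed pivalic anhydride 6 (not isolated)
Conditions: t-BuCOCl, Et3N, THF, −20 °C; then 5, LiCl, rt
Reagents that add atoms: none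
Why: N-Acylation of the oxazolidinone through the mixed anhydride, which is attacked at the less hindered (non-pivaloyl) carbonyl.

Step 4
Reactants: 7 (S)-4-benzyl-3-{2-[1-(methoxycarbonyl)cyclopent-3-en-1-yl]acetyl}-1,3-oxazolidin-2-one; 8 methyl acrylate
Product: 9 methyl 1-{(2S)-1-[(S)-4-benzyl-2-oxo-1,3-oxazolidin-3-yl]-5-methoxy-1,5-dioxopentan-2-yl}cyclopent-3-ene-1-carboxylate
Conditions: TiCl4, Ti(OiPr)4 (3:1), iPr2NEt, CH2Cl2, 0 °C; then 8, 0 °C
Reagents that add atoms: none
Why: Auxiliary-controlled Michael addition of the chelated Z titanium enolate of the imide to the acrylate. The acceptor should approach the enolate face opposite the benzyl group, in the same sense as in alkylations of such enolates, which sets C6 as drawn. This is the only stereocentre of the route set by an external chiral source.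

Step 5
Reactants: 9 methyl 1-{(2S)-1-[(S)-4-benzyl-2-oxo-1,3-oxazolidin-3-yl]-5-methoxy-1,5-dioxopentan-2-yl}cyclopent-3-ene-1-carboxylate
Product: 11 methyl 3-[(4S)-1-oxo-2-oxaspiro[4.4]non-7-en-4-yl]propanoate, via hydroxy diester 10 (not isolated)
Conditions: NaBH4, THF–H2O, 0 °C → rt; then TsOH (cat.), toluene, 60 °C
Reagents that add atoms: none
Why: Reductive cleavage of the N-acyl oxazolidinone to the primary alcohol (methyl esters should survive borohydride), then acid-equilibrated lactonisation. The five-membered spiro lactone onto the C9 ester is favoured over the six-membered alternative by ring size and by the gem-disubstitution at C8. The auxiliary is recovered.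

Step 6
Reactants: 11 methyl 3-[(4S)-1-oxo-2-oxaspiro[4.4]non-7-en-4-yl]propanoate
Product: 13 methyl (4S)-4-[(tert-butyldimethylsilyloxy)methyl]-1-oxospiro[4.4]non-7-ene-2-carboxylate (C2 epimers), via hydroxy keto ester 12 (not isolated)
Conditions: LiN(SiMe3)2 (2.2 equiv), THF, −78 → 0 °C; AcOH; then t-BuMe2SiCl, imidazole, DMF, rt
Reagents that add atoms: tert-butyldimethylsilyl chloride, CC(C)(C)[Si](C)(C)Cl
Why: Intramolecular Claisen (Dieckmann-type) acylation: the only enolisable carbon of 11 (C10) attacks the lactone carbonyl (C9) and closes ring B, driven by formation of the β-keto ester enolate. The released primary alcohol is silylated so that C6 carries no acidifying group in the next steps.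

Step 7
Reactants: 13 methyl (4S)-4-[(tert-butyldimethylsilyloxy)methyl]-1-oxospiro[4.4]non-7-ene-2-carboxylate
Product: 15 methyl (4S)-4-[(tert-butyldimethylsilyloxy)methyl]-1-oxospiro[4.4]nona-2,7-diene-2-carboxylate, via phenylselenide 14 (not isolated)
Conditions: NaH, THF, 0 °C; PhSeBr, −78 °C; then H2O2, pyridine, CH2Cl2, 0 °C
Reagents that add atoms: none
Why: Selenenylation of the β-keto ester enolate (fast enough at −78 °C to spare the ring D alkene) and selenoxide syn-elimination, which can only go towards C5. The alkylidene β-keto ester is used crude.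

Step 8
Reactants: 15 methyl (4S)-4-[(tert-butyldimethylsilyloxy)methyl]-1-oxospiro[4.4]nona-2,7-diene-2-carboxylate; 16 tert-butyl[(1-methoxyethenyl)oxy]dimethylsilane
Product: 18 methyl 4-[(tert-butyldimethylsilyloxy)methyl]-3-(2-methoxy-2-oxoethyl)-1-oxospiro[4.4]non-7-ene-2-carboxylate (3,4-trans; C2 epimers), via silyl enol ether 17 (not isolated)
Conditions: Sc(OTf)3 (5 mol %), CH2Cl2, −78 °C; then aq. citric acid, THF
Reagents that add atoms: none
Why: Mukaiyama–Michael addition to the doubly activated enone under non-basic conditions, so C6 cannot epimerise through a dienolate. The nucleophile should add to C5 on the face opposite the adjacent C6 substituent, which places C4 trans to C7.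

Step 9
Reactants: 18 methyl 4-[(tert-butyldimethylsilyloxy)methyl]-3-(2-methoxy-2-oxoethyl)-1-oxospiro[4.4]non-7-ene-2-carboxylate; 19 1,3-dibromopropane
Product: 20 methyl 2-(3-bromopropyl)-4-[(tert-butyldimethylsilyloxy)methyl]-3-(2-methoxy-2-oxoethyl)-1-oxospiro[4.4]non-7-ene-2-carboxylate (bromopropyl trans to the acetate arm)
Conditions: Cs2CO3, 19 (5 equiv), DMF, rt
Reagents that add atoms: none
Why: C-Alkylation of the β-keto ester enolate by a primary bromide. The electrophile should enter anti to the vicinal C5 substituent, so C1 is trans to C4 and the C20 ester is α, which fixes the trans A/B fusion in advance.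

Step 10
Reactants: 20 methyl 2-(3-bromopropyl)-4-[(tert-butyldimethylsilyloxy)methyl]-3-(2-methoxy-2-oxoethyl)-1-oxospiro[4.4]non-7-ene-2-carboxylate
Product: 22 tricyclic keto diester (rings A and B and D): 9-oxo-5β-H-4β-methyl-4α,10α-bis(methoxycarbonyl)-6β-[(tert-butyldimethylsilyloxy)methyl] trans-hydrindane with ring D (cyclopent-13(16)-ene) spiro at C8, via ring-closed C4-H ester 21 (not isolated)
Conditions: LiN(iPr)2, THF–DMPU, −78 → 0 °C; then LiN(iPr)2, −78 °C; MeI, −78 → 0 °C
Reagents that add atoms: iodomethane, CI
Why: C4 is the only enolisable carbon of 20 (the C9 ketone has no α-hydrogen), and its ester enolate closes ring A by 6-exo-tet alkylation at C3. In the rigid trans-fused chair the second enolate is methylated from the equatorial direction, because the axial approach is blocked 1,3-diaxially by the C10 ester; this gives the 4β-methyl and the axial 4α-ester.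

Step 11
Reactants: 22 tricyclic keto diester with 6β-silyloxymethyl group
Product: 23 tricyclic keto diester C7 acid: 9-oxo-4β-methyl-4α,10α-bis(methoxycarbonyl)-6β-carboxylic acid with ring D cyclopentene
Conditions: CrO3, H2SO4, acetone–H2O, 0 °C → rt
Reagents that add atoms: water, O
Why: Jones oxidation cleaves the primary silyl ether in the acidic medium and oxidises the alcohol through the aldehyde hydrate to the acid; the isolated alkene, the non-enolisable ketone and the esters should be inert.

Step 12
Reactants: 23 tricyclic keto diester C7 acid
Product: 25 hydroxy lactone: 7,16-lactone (C16–O on the C6 face) with 13-OH on the C9 face; 9-oxo; 4β-methyl-4α,10α-bis(methoxycarbonyl), via epoxy acid 24 (not isolated)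
Conditions: 3-ClC6H4CO3H, CH2Cl2, 0 °C → rt; then camphorsulfonic acid (cat.)
Reagents that add atoms: 3-chloroperoxybenzoic acid, OOC(=O)c1cccc(Cl)c1
Why: Epoxidation of the ring D alkene should occur on the C9 face, which is flanked only by the flat C9 carbonyl, whereas the C6 face carries the β-carboxyl. The carboxyl then opens the epoxide anti in a 6-exo manner and, being β, reaches only the olefinic carbon bound to the β-methylene C15, which becomes C16. This distinguishes C16 from C13 and makes C8 a stereocentre of the required configuration.

Step 13
Reactants: 25 hydroxy lactone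
Product: 26 keto lactone: 13-oxo-7,16-lactone; 9-oxo; 4β-methyl-4α,10α-bis(methoxycarbonyl)
Conditions: Dess–Martin periodinane, NaHCO3, CH2Cl2, 0 °C → rt
Reagents that add atoms: none
Why: Neutral oxidation of the secondary alcohol to the ketone; the bridged lactone prevents epimerisation at C16.

Step 14
Reactants: 26 keto lactone; 27 vinylmagnesium bromide
Product: 28 13-hydroxy-13-vinyl 7,16-lactone (vinyl on the C9 face and hydroxyl on the C6 face); 9-oxo; 4β-methyl-4α,10α-bis(methoxycarbonyl)
Conditions: CeCl3, 27 (1.1 equiv), THF, −78 °C
Reagents that add atoms: none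
Why: Organocerium 1,2-addition to the reactive α-acyloxy ketone; the neopentyl C9 ketone, the lactone and the tertiary esters should not compete at −78 °C. The reagent attacks the exo face of the two-carbon bridge of the oxabicyclo[3.2.1]octanone, anti to the C16–O bond. This is the C9 face, which is still open because C9 is trigonal, so the vinyl group points towards C9.

Step 15
Reactants: 28 13-hydroxy-13-vinyl 7,16-lactone
Product: 29 13-(trimethylsilyloxy)-13-vinyl 7,16-lactone; 9-oxo
Conditions: Me3SiOTf, Et3N, CH2Cl2, −78 → 0 °C
Reagents that add atoms: trimethylsilyl trifluoromethanesulfonate, C[Si](C)(C)OS(=O)(=O)C(F)(F)F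
Why: Silylation of the tertiary alcohol so that only the C9 alkoxide is acylated in the next step; the C9 ketone cannot form a silyl enol ether.

Step 16
Reactants: 29 13-(trimethylsilyloxy)-13-vinyl 7,16-lactone; 27 vinylmagnesium bromide
Product: 31 9α-(methoxycarbonyloxy)-9β-vinyl-13-(trimethylsilyloxy)-13-vinyl 7,16-lactone, via cerium alkoxide 30 (not isolated)
Conditions: CeCl3, 27, THF, −78 → 0 °C; then ClCO2Me, 0 °C
Reagents that add atoms: methyl chloroformate, COC(=O)Cl
Why: 1,2-Addition to the non-enolisable ketone from the β face, anti to the axial C10 ester (the same bias as for a cyclopentanone next to an angular group on a trans-hydrindane), gives 9β-vinyl and 9α-O. Trapping the alkoxide cold as the carbonate forestalls retro-aldol cleavage towards C10 and supplies the leaving group.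

Step 17
Reactants: 31 9α-(methoxycarbonyloxy)-9β-vinyl-13-(trimethylsilyloxy)-13-vinyl 7,16-lactone
Product: 33 metathesis precursor: 9α-vinyl (9β-H)-13-hydroxy-13-vinyl 7,16-lactone of the ring A/B/D spirocycle; 4β-methyl-4α,10α-bis(methoxycarbonyl), via silyl ether 32 (not isolated)
Conditions: Pd(OAc)2 (5 mol %), n-Bu3P, HCO2H, Et3N, THF, 40 °C; then AcOH–THF–H2O, rt
Reagents that add atoms: none
Why: Palladium-catalysed formate hydrogenolysis of the tertiary allylic carbonate: zerovalent palladium ionises the carbonate anti to the leaving group, so the metal lies on the β face, which is also the less hindered one. Formate then delivers hydride from the metal to the more substituted allyl terminus C9, so H9 is β, the vinyl group ends α and the double bond stays terminal. C8 and C10 have no hydrogen, so diene formation is excluded, and mild acid then removes the trimethylsilyl ether.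

Step 18
Reactants: 33 metathesis precursor
Product: 34 tetracyclic C11=C12 alkene: 13-hydroxy-7,16-lactone with rings A to D; 4β-methyl-4α,10α-bis(methoxycarbonyl)
Conditions: (H2IMes)(PCy3)Cl2Ru=CHPh (second-generation Grubbs catalyst, 10 mol %), CH2Cl2 (0.005 M), 40 °C, argon purge
Reagents that add atoms: none
Why: The ruthenium benzylidene exchanges with one terminal alkene (probably the vinyl carbinol, whose free hydroxyl assists initiation); the new alkylidene undergoes [2+2] cycloaddition with the second vinyl group and cycloreversion of the ruthenacyclobutane forms C11=C12 and a ruthenium methylidene that carries the chain. The closest known reaction type is ring-closing metathesis of a cyclopentane bearing a vinyl group and, in a cis-1,3 relation, an allyl-type arm, which gives a bicyclo[3.2.1]oct-2-ene. Ring C closes as a six-membered carbocycle across the 1,3-positions C8 and C13 of ring D; the ring size allows only the cis alkene. No stereocentre is created. The step needs ring closure to outrun intermolecular metathesis; this is secured by the syn placement of the two vinyl groups on the C9 face (set in steps 14 and 17), by the spiro atom that fixes their distance, by high dilution and by loss of the volatile alkene. No other ring can form because 33 has no other alkene.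

Step 19
Reactants: 34 tetracyclic C11=C12 alkene
Product: 35 saturated tetracyclic 13-hydroxy-7,16-lactone; 4β-methyl-4α,10α-bis(methoxycarbonyl)
Conditions: H2 (1 atm), Pd/C, EtOAc, rt
Reagents that add atoms: none
Why: Heterogeneous hydrogenation of the strained cis-disubstituted alkene; the allylic C13–O bond is at a bridgehead and should not undergo hydrogenolysis.

Step 20
Reactants: 35 saturated tetracyclic 13-hydroxy-7,16-lactone
Product: 36 trimethyl 13,16-dihydroxy-17-norgibberellane-7,19,20-trioate (16-OH on the C6 face; 13,16-cis-diol)
Conditions: NaOMe, MeOH, 0 °C → rt; neutralise with AcOH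
Reagents that add atoms: methanol, CO
Why: Methanolysis of the bridged lactone releases the C7 methyl ester and the C16 alcohol. Methoxide also equilibrates C6, where the natural 6β-ester (trans to C4 and clear of the axial C19 ester) is the more stable epimer.

Step 21
Reactants: 36 trimethyl 13,16-dihydroxy-17-norgibberellane-7,19,20-trioate
Product: 37 trimethyl 13-hydroxy-16-oxo-17-norgibberellane-7,19,20-trioate
Conditions: Dess–Martin periodinane, NaHCO3, CH2Cl2, rt
Reagents that add atoms: none
Why: Buffered oxidation of the secondary alcohol; the tertiary alcohol is inert and the neutral conditions should avoid α-ketol rearrangement.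

Step 22
Reactants: 37 trimethyl 13-hydroxy-16-oxo-17-norgibberellane-7,19,20-trioate
Product: 38 trimethyl 16-oxo-13-(trimethylsilyloxy)-17-norgibberellane-7,19,20-trioate
Conditions: Me3SiCl, imidazole, DMF, rt
Reagents that add atoms: chlorotrimethylsilane, C[Si](C)(C)Cl
Why: Silylation masks the tertiary hydroxyl so that the basic ylide of the next step cannot form the α-ketol alkoxide that would rearrange the C/D system.

Step 23
Reactants: 38 trimethyl 16-oxo-13-(trimethylsilyloxy)-17-norgibberellane-7,19,20-trioate
Product: 40 trimethyl 13-hydroxygibberell-16-ene-7,19,20-trioate (trimethyl ester of the target), via silyl ether 39 (not isolated)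
Conditions: Ph3PCH3Br, KOtBu, THF, 0 → 60 °C; then AcOH–THF–H2O, rt
Reagents that add atoms: methyltriphenylphosphonium bromide, C[P+](c1ccccc1)(c1ccccc1)c1ccccc1.[Br-]
Why: Wittig methylenation of the bridged cyclopentanone installs C17. Any epimerisation at C6 by the ylide leads to the stable natural epimer, and mild acid removes the silyl ether without touching the allylic alcohol.

Step 24
Reactants: 40 trimethyl 13-hydroxygibberell-16-ene-7,19,20-trioate
Product: 41 13-hydroxygibberell-16-ene-7,19,20-trioic acid (the target gibberellin)
Conditions: n-PrSH, n-BuLi, HMPA, 0 °C → rt; then dilute HCl to pH 3, 0 °C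
Reagents that add atoms: none
Why: SN2 demethylation by the thiolate at the three O-methyl carbons cleaves the hindered tertiary esters at C4 and C10 as well, without acyl attack. It avoids both the strong acid that would rearrange the 13-hydroxy-16-ene and the hydroxide that would epimerise C6.

## Compound list

1 | methyl cyclopent-3-ene-1-carboxylate | COC(=O)C1CC=CC1 | starting material
2 | tert-butyl bromoacetate | BrCC(=O)OC(C)(C)C | starting material
3 | methyl 1-(2-tert-butoxy-2-oxoethyl)cyclopent-3-ene-1-carboxylate | COC(=O)C1(CC(=O)OC(C)(C)C)CC=CC1 | intermediate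
4 | 2-[1-(methoxycarbonyl)cyclopent-3-en-1-yl]acetic acid | COC(=O)C1(CC(=O)O)CC=CC1 | intermediate
5 | (S)-4-benzyl-1,3-oxazolidin-2-one | O=C1OC[C@H](Cc2ccccc2)N1 | starting material
6 | mixed anhydride of 4 and pivalic acid | COC(=O)C1(CC(=O)OC(=O)C(C)(C)C)CC=CC1 | intermediate (not isolated)
7 | (S)-4-benzyl-3-{2-[1-(methoxycarbonyl)cyclopent-3-en-1-yl]acetyl}-1,3-oxazolidin-2-one | COC(=O)C1(CC(=O)N2[C@@H](Cc3ccccc3)COC2=O)CC=CC1 | intermediate
8 | methyl acrylate | C=CC(=O)OC | starting material
9 | methyl 1-{(2S)-1-[(S)-4-benzyl-2-oxo-1,3-oxazolidin-3-yl]-5-methoxy-1,5-dioxopentan-2-yl}cyclopent-3-ene-1-carboxylate | COC(=O)CC[C@H](C(=O)N1[C@@H](Cc2ccccc2)COC1=O)C1(C(=O)OC)CC=CC1 | intermediate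
10 | methyl 1-[(2S)-1-hydroxy-5-methoxy-5-oxopentan-2-yl]cyclopent-3-ene-1-carboxylate | COC(=O)CC[C@H](CO)C1(C(=O)OC)CC=CC1 | intermediate (not isolated)
11 | methyl 3-[(4S)-1-oxo-2-oxaspiro[4.4]non-7-en-4-yl]propanoate | COC(=O)CC[C@@H]1COC(=O)C12CC=CC2 | intermediate
12 | methyl (4S)-4-(hydroxymethyl)-1-oxospiro[4.4]non-7-ene-2-carboxylate (C2 epimers) | COC(=O)C1C[C@H](CO)C2(CC=CC2)C1=O | intermediate (not isolated)
13 | methyl (4S)-4-[(tert-butyldimethylsilyloxy)methyl]-1-oxospiro[4.4]non-7-ene-2-carboxylate (C2 epimers) | COC(=O)C1C[C@H](CO[Si](C)(C)C(C)(C)C)C2(CC=CC2)C1=O | intermediate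
14 | methyl (4S)-4-[(tert-butyldimethylsilyloxy)methyl]-1-oxo-2-(phenylselanyl)spiro[4.4]non-7-ene-2-carboxylate | COC(=O)C1([Se]c2ccccc2)C[C@H](CO[Si](C)(C)C(C)(C)C)C3(CC=CC3)C1=O | intermediate (not isolated)
15 | methyl (4S)-4-[(tert-butyldimethylsilyloxy)methyl]-1-oxospiro[4.4]nona-2,7-diene-2-carboxylate | COC(=O)C1=C[C@H](CO[Si](C)(C)C(C)(C)C)C2(CC=CC2)C1=O | intermediate
16 | tert-butyl[(1-methoxyethenyl)oxy]dimethylsilane | C=C(OC)O[Si](C)(C)C(C)(C)C | starting material
17 | methyl 1-(tert-butyldimethylsilyloxy)-4-[(tert-butyldimethylsilyloxy)methyl]-3-(2-methoxy-2-oxoethyl)spiro[4.4]nona-1,7-diene-2-carboxylate (3,4-trans) | COC(=O)C[C@H]1[C@H](CO[Si](C)(C)C(C)(C)C)C2(CC=CC2)C(O[Si](C)(C)C(C)(C)C)=C1C(=O)OC | intermediate (not isolated)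
18 | methyl 4-[(tert-butyldimethylsilyloxy)methyl]-3-(2-methoxy-2-oxoethyl)-1-oxospiro[4.4]non-7-ene-2-carboxylate (3,4-trans; C2 epimers) | COC(=O)C[C@H]1[C@H](CO[Si](C)(C)C(C)(C)C)C2(CC=CC2)C(=O)C1C(=O)OC | intermediate
19 | 1,3-dibromopropane | BrCCCBr | starting material
20 | methyl 2-(3-bromopropyl)-4-[(tert-butyldimethylsilyloxy)methyl]-3-(2-methoxy-2-oxoethyl)-1-oxospiro[4.4]non-7-ene-2-carboxylate (2,3-trans; 3,4-trans) | COC(=O)C[C@H]1[C@H](CO[Si](C)(C)C(C)(C)C)C2(CC=CC2)C(=O)[C@@]1(CCCBr)C(=O)OC | intermediate
21 | tricyclic keto diester without the C4 methyl (C4 epimers): 9-oxo-5β-H-4,10α-bis(methoxycarbonyl)-6β-(silyloxymethyl) trans-hydrindane, ring D cyclopentene spiro at C8 | O=C1[C@]2(C(=O)OC)CCCC(C(=O)OC)[C@H]2[C@H](CO[Si](C)(C)C(C)(C)C)C13CC=CC3 | intermediate (not isolated)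
22 | tricyclic keto diester: 9-oxo-5β-H-4β-methyl-4α,10α-bis(methoxycarbonyl)-6β-[(tert-butyldimethylsilyloxy)methyl] trans-hydrindane, ring D cyclopentene spiro at C8 | O=C1[C@]2(C(=O)OC)CCC[C@@](C)(C(=O)OC)[C@H]2[C@H](CO[Si](C)(C)C(C)(C)C)C13CC=CC3 | intermediate
23 | C7 acid of the tricyclic keto diester (6β-CO2H) | O=C1[C@]2(C(=O)OC)CCC[C@@](C)(C(=O)OC)[C@H]2[C@H](C(=O)O)C13CC=CC3 | intermediate
24 | epoxy acid: 13,16-epoxide on the C9 face of ring D | O=C1[C@]2(C(=O)OC)CCC[C@@](C)(C(=O)OC)[C@H]2[C@H](C(=O)O)[C@]13C[C@@H]4O[C@@H]4C3 | intermediate (not isolated)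
25 | hydroxy lactone: 7,16-lactone (C16–O on the C6 face), 13-OH on the C9 face, 9-oxo | O=C1[C@]2(C(=O)OC)CCC[C@@](C)(C(=O)OC)[C@H]2[C@@H]3C(=O)O[C@@H]4C[C@]13C[C@H]4O | intermediate
26 | keto lactone: 9,13-dioxo-7,16-lactone | O=C1[C@]2(C(=O)OC)CCC[C@@](C)(C(=O)OC)[C@H]2[C@@H]3C(=O)O[C@@H]4C[C@]13CC4=O | intermediate
27 | vinylmagnesium bromide | C=C[Mg]Br | starting material
28 | 13-hydroxy-13-vinyl-9-oxo-7,16-lactone (vinyl on the C9 face) | O=C1[C@]2(C(=O)OC)CCC[C@@](C)(C(=O)OC)[C@H]2[C@@H]3C(=O)O[C@@H]4C[C@]13C[C@@]4(O)C=C | intermediate
29 | 13-(trimethylsilyloxy)-13-vinyl-9-oxo-7,16-lactone | O=C1[C@]2(C(=O)OC)CCC[C@@](C)(C(=O)OC)[C@H]2[C@@H]3C(=O)O[C@@H]4C[C@]13C[C@@]4(O[Si](C)(C)C)C=C | intermediate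
30 | dichlorocerium 9α-alkoxide of the 9β-vinyl adduct | Cl[Ce](Cl)O[C@@]1(C=C)[C@]2(C(=O)OC)CCC[C@@](C)(C(=O)OC)[C@H]2[C@@H]3C(=O)O[C@@H]4C[C@]13C[C@@]4(O[Si](C)(C)C)C=C | intermediate (not isolated)
31 | 9α-(methoxycarbonyloxy)-9β-vinyl-13-(trimethylsilyloxy)-13-vinyl-7,16-lactone | COC(=O)O[C@@]1(C=C)[C@]2(C(=O)OC)CCC[C@@](C)(C(=O)OC)[C@H]2[C@@H]3C(=O)O[C@@H]4C[C@]13C[C@@]4(O[Si](C)(C)C)C=C | intermediate
32 | 13-O-trimethylsilyl ether of 33 | C=C[C@H]1[C@]2(C(=O)OC)CCC[C@@](C)(C(=O)OC)[C@H]2[C@@H]3C(=O)O[C@@H]4C[C@]13C[C@@]4(O[Si](C)(C)C)C=C | intermediate (not isolated)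
33 | metathesis precursor: spiro rings B/D divinyl carbinol, 9α-vinyl (9β-H), 13-hydroxy-13-vinyl, 7,16-lactone | C=C[C@H]1[C@]2(C(=O)OC)CCC[C@@](C)(C(=O)OC)[C@H]2[C@@H]3C(=O)O[C@@H]4C[C@]13C[C@@]4(O)C=C | intermediate
34 | tetracyclic C11=C12 alkene, 13-hydroxy-7,16-lactone | O1[C@@H]2C[C@]34C[C@@]2(O)C=C[C@H]3[C@]5(C(=O)OC)CCC[C@@](C)(C(=O)OC)[C@H]5[C@@H]4C1=O | intermediate
35 | saturated tetracyclic 13-hydroxy-7,16-lactone | O1[C@@H]2C[C@]34C[C@@]2(O)CC[C@H]3[C@]5(C(=O)OC)CCC[C@@](C)(C(=O)OC)[C@H]5[C@@H]4C1=O | intermediate
36 | trimethyl 13,16-dihydroxy-17-norgibberellane-7,19,20-trioate (16-OH on the C6 face; 13,16-cis-diol) | O[C@@H]1C[C@]23C[C@@]1(O)CC[C@H]2[C@]1(C(=O)OC)CCC[C@@](C)(C(=O)OC)[C@H]1[C@@H]3C(=O)OC | intermediate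
37 | trimethyl 13-hydroxy-16-oxo-17-norgibberellane-7,19,20-trioate | O=C1C[C@]23C[C@@]1(O)CC[C@H]2[C@]1(C(=O)OC)CCC[C@@](C)(C(=O)OC)[C@H]1[C@@H]3C(=O)OC | intermediate
38 | trimethyl 16-oxo-13-(trimethylsilyloxy)-17-norgibberellane-7,19,20-trioate | O=C1C[C@]23C[C@@]1(O[Si](C)(C)C)CC[C@H]2[C@]1(C(=O)OC)CCC[C@@](C)(C(=O)OC)[C@H]1[C@@H]3C(=O)OC | intermediate
39 | trimethyl 13-(trimethylsilyloxy)gibberell-16-ene-7,19,20-trioate | C=C1C[C@]23C[C@@]1(O[Si](C)(C)C)CC[C@H]2[C@]1(C(=O)OC)CCC[C@@](C)(C(=O)OC)[C@H]1[C@@H]3C(=O)OC | intermediate (not isolated)
40 | trimethyl 13-hydroxygibberell-16-ene-7,19,20-trioate (trimethyl ester of the target) | C=C1C[C@]23C[C@@]1(O)CC[C@H]2[C@]1(C(=O)OC)CCC[C@@](C)(C(=O)OC)[C@H]1[C@@H]3C(=O)OC | intermediate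
41 | 13-hydroxygibberell-16-ene-7,19,20-trioic acid (the target gibberellin: 4β-methyl; 4α-, 6β- and 10α-carboxyl; 13-hydroxy; 16-methylene) | C=C1C[C@]23C[C@@]1(O)CC[C@H]2[C@]1(C(=O)O)CCC[C@@](C)(C(=O)O)[C@H]1[C@@H]3C(=O)O | target

## Step count and least certain steps

Total step count: 24. Longest linear sequence: 24 steps (1 → 41); the route is fully linear.

**Step 18 (key step).** Both alkenes are hindered: the C9 vinyl group lies between two quaternary carbons and the other is a tertiary carbinol. The lactone bridge also twists ring D, so initiation and ring closure may be slow enough for intermolecular metathesis and catalyst decay to take over, or the closure may be reversible because the doubly bridged ring D is strained.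

Fallback: the bridge is removed before the metathesis. Starting from 33, methanolysis with NaOMe in MeOH would open the lactone to the unbridged dihydroxy triester F1, which has a free secondary hydroxyl at C16 and the C7 methyl ester. Ring-closing metathesis of the conformationally freer diene F1 with (H2IMes)(PCy3)Cl2Ru=CHPh would give the tetracyclic alkene diol F2. Hydrogenation of F2 over Pd/C returns to the route at 36.

**Step 17.** The hydride may be transferred to the unhindered allyl terminus C12 instead of the congested C9, which would leave an internal alkene. Facial control at C9 may also be incomplete if the allyl complex equilibrates.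

Fallback by hydroboration, which sets out from 25, where no alkene is present: methylenation of the C9 ketone with Zn, CH2Br2 and TiCl4 would give the exocyclic alkene F3. Hydroboration with BH3·THF from the β face, anti to the C10 ester, followed by oxidation with NaBO3, would give the diol F4 with H9 β. Selective oxidation of the primary alcohol (TEMPO, PhI(OAc)2) would give the aldehyde F5, and Wittig methylenation with Ph3P=CH2 would give the 9α-vinyl alcohol F6. Dess–Martin oxidation would then give the ketone F7, and addition of 27 with CeCl3 on the exo face of the bridged lactone rejoins the route at 33. This sequence also avoids the competition between the C9 ketone and the lactone in step 16. In return, the C13 addition has to take place next to the C9 vinyl group.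

**Step 12.** The peracid may be drawn to the C6 face by hydrogen bonding to the carboxyl group, which would give an epoxide that cannot be opened intramolecularly. Baeyer–Villiger oxidation of the C9 ketone may also compete.

Fallback that does not depend on the face of attack: iodolactonisation of 23 (I2, NaHCO3, MeCN–H2O) would give the iodolactone F8, because only the iodonium ion on the C9 face can be captured anti by the carboxyl. Radical oxygenation of the C–I bond (Bu3SnH, air, toluene) would give the C13 alcohols, 25 together with its epimer F9. Both would be oxidised by Dess–Martin periodinane to 26, where the route is rejoined.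

**Step 4.** Enolate addition at the α-carbon next to the quaternary C8 may be slow, so that acrylate oligomerisation or double addition competes, and the facial selectivity may suffer from competing chelation by the C9 ester.

Fallback by resolution: from 3, deprotonation with LiN(iPr)2 and addition to 8 would give the racemic triester F10. Acidolysis with CF3CO2H, followed by crystallisation of the salt with one enantiomer of 1-phenylethylamine (to be chosen by screening), would give the (S)-acid F11. Chemoselective reduction of the carboxyl group with BH3·SMe2 would give 10, which lactonises to 11 as in step 5.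

## Further compounds

F1 | step 18 | unbridged diene: 9α-vinyl, 13-hydroxy-13-vinyl, 16-hydroxy (C6 face), trimethyl ester | C=C[C@H]1[C@]2(C(=O)OC)CCC[C@@](C)(C(=O)OC)[C@H]2[C@H](C(=O)OC)[C@]13C[C@@H](O)[C@](O)(C=C)C3
F2 | step 18 | tetracyclic C11=C12 alkene 13,16-diol trimethyl ester | O[C@@H]1C[C@]23C[C@@]1(O)C=C[C@H]2[C@]1(C(=O)OC)CCC[C@@](C)(C(=O)OC)[C@H]1[C@@H]3C(=O)OC
F3 | step 17 | 9-methylidene hydroxy lactone | C=C1[C@]2(C(=O)OC)CCC[C@@](C)(C(=O)OC)[C@H]2[C@@H]3C(=O)O[C@@H]4C[C@]13C[C@H]4O
F4 | step 17 | 9α-(hydroxymethyl) (9β-H) hydroxy lactone | OC[C@H]1[C@]2(C(=O)OC)CCC[C@@](C)(C(=O)OC)[C@H]2[C@@H]3C(=O)O[C@@H]4C[C@]13C[C@H]4O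
F5 | step 17 | 9α-formyl hydroxy lactone | O=C[C@H]1[C@]2(C(=O)OC)CCC[C@@](C)(C(=O)OC)[C@H]2[C@@H]3C(=O)O[C@@H]4C[C@]13C[C@H]4O
F6 | step 17 | 9α-vinyl 13-hydroxy lactone | C=C[C@H]1[C@]2(C(=O)OC)CCC[C@@](C)(C(=O)OC)[C@H]2[C@@H]3C(=O)O[C@@H]4C[C@]13C[C@H]4O
F7 | step 17 | 9α-vinyl 13-oxo lactone | C=C[C@H]1[C@]2(C(=O)OC)CCC[C@@](C)(C(=O)OC)[C@H]2[C@@H]3C(=O)O[C@@H]4C[C@]13CC4=O
F8 | step 12 | iodolactone: 7,16-lactone with 13-iodide on the C9 face | O=C1[C@]2(C(=O)OC)CCC[C@@](C)(C(=O)OC)[C@H]2[C@@H]3C(=O)O[C@@H]4C[C@]13C[C@H]4I
F9 | step 12 | 13-epimer of 25 (13-OH on the C6 face) | O=C1[C@]2(C(=O)OC)CCC[C@@](C)(C(=O)OC)[C@H]2[C@@H]3C(=O)O[C@@H]4C[C@]13C[C@@H]4O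
F10 | step 4 | racemic 1-tert-butyl 5-methyl 2-[1-(methoxycarbonyl)cyclopent-3-en-1-yl]pentanedioate | COC(=O)CCC(C(=O)OC(C)(C)C)C1(C(=O)OC)CC=CC1
F11 | step 4 | (2S)-5-methoxy-2-[1-(methoxycarbonyl)cyclopent-3-en-1-yl]-5-oxopentanoic acid | COC(=O)CC[C@H](C(=O)O)C1(C(=O)OC)CC=CC1
A1 | alternative 1 | tetracyclic ring A dienone with ring C ketone, 8-propargyl and 10-benzyloxymethyl groups | C#CC[C@]23CCC(=O)C[C@H]2[C@]1(COCc4ccccc4)C=CC(=O)C(C(=O)OC)=C1[C@@H]3C(=O)OC
A2 | alternative 2 | tetracyclic bicyclo[3.2.1]octadiene allylsilane with 13-silyloxy group | C[Si](C)(C)CC1=C[C@]23C[C@@]1(O[Si](C)(C)C(C)(C)C)C=C[C@H]2[C@]1(C(=O)OC)CCC[C@@](C)(C(=O)OC)[C@H]1[C@@H]3C(=O)OC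
A3 | alternative 3 | dimethyl 13-hydroxygibberell-16-ene-7,19-dioate (20-methyl relative of the target as its dimethyl ester) | C=C1C[C@]23C[C@@]1(O)CC[C@H]2[C@]1(C)CCC[C@@](C)(C(=O)OC)[C@H]1[C@@H]3C(=O)OC
A4 | alternative 3 | steviol | C=C1C[C@]23C[C@@]1(O)CC[C@H]2[C@]1(C)CCC[C@@](C)(C(=O)O)[C@H]1CC3
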